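**Retrosynthetic overview**
1. Last operation (key step): the seven-membered lactone and the pyranone close together from an open diaryl-ether triol acid and a C5 enoic acid in P2O5/MeSO3H (lactonization plus Friedel–Crafts acylation/oxa-Michael addition; three bonds, two rings).
2. The triol acid comes from global demethylation of a fully O-methylated diaryl ether.
3. The diaryl ether comes from SNAr of a ring B phenol with a single free OH (ether regiochemistry fixed) on a ring A aryl fluoride flanked by CHO and CO2Me.
4. Ring A fluoride: one-pot double ortho-metalation (formylation, then methoxycarbonylation) of a fluoroanisole. Ring B phenol: Dakin oxidation of a dimethoxybenzaldehyde.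
5. Ring order: both benzene rings are bought; the dioxepinone and pyranone rings form last, in the same flask.

Assumption: the target SMILES has no stereocentre, so Mollicellin A is achiral and no enantiocontrol is needed; compounds are numbered in the order of the forward route.

**Route**

Step 1
Reactants: 1 3-fluoro-5-methylanisole
Product: 6 methyl 2-fluoro-3-formyl-4-methoxy-6-methylbenzoate, via aryllithium 2 (not isolated), via lithium amino alkoxide 3 (not isolated), via lithiated amino alkoxide 4 (not isolated), via ester amino alkoxide 5 (not isolated)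
Conditions: n-BuLi, THF, −78 °C; DMF (1.0 equiv), −78 °C; PMDTA, s-BuLi, −78 °C; ClCO2Me, −78 → 0 °C; 1 M HCl
Reagents that add atoms: N,N-dimethylformamide CN(C)C=O; methyl chloroformate COC(=O)Cl
Why: Two directed ortho-metalations in one pot, in which n-BuLi removes the proton flanked by F and OMe, DMF traps the aryllithium as a tetrahedral lithium α-amino alkoxide that masks the aldehyde (Comins-type in situ protection), PMDTA-activated s-BuLi then deprotonates under acidity control next to fluorine and not next to OMe, and methyl chloroformate acylates the hindered aryllithium once; no stereocentre remains after hydrolysis.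

Step 2
Reactants: 7 2,4-dimethoxy-6-methylbenzaldehyde
Product: 9 2,4-dimethoxy-6-methylphenol, via aryl formate 8 (not isolated)
Conditions: mCPBA, CH2Cl2, 0 °C → rt; NaHCO3 wash; K2CO3 (cat.), MeOH, rt
Reagents that add atoms: 3-chloroperoxybenzoic acid (mCPBA) OOC(=O)c1cccc(Cl)c1
Why: Baeyer–Villiger (Dakin-type) oxidation, in which the electron-rich di-ortho-substituted aryl group migrates in the Criegee adduct to give the aryl formate that methanol then transesterifies to the phenol; no stereocentre is formed.

Step 3
Reactants: 6 methyl 2-fluoro-3-formyl-4-methoxy-6-methylbenzoate; 9 2,4-dimethoxy-6-methylphenol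
Product: 10 methyl 2-(2,4-dimethoxy-6-methylphenoxy)-3-formyl-4-methoxy-6-methylbenzoate
Conditions: K2CO3, DMF, 80 °C, argon
Reagents that add atoms: none
Why: SNAr (addition–elimination) at a fluoride activated by an ortho formyl and an ortho ester group, with the only phenolic OH of 9 fixing which ring B oxygen becomes the ether; no stereocentre is formed.

Step 4
Reactants: 10 methyl 2-(2,4-dimethoxy-6-methylphenoxy)-3-formyl-4-methoxy-6-methylbenzoate
Product: 11 2-(2,4-dihydroxy-6-methylphenoxy)-3-formyl-4-hydroxy-6-methylbenzoic acid
Conditions: BBr3 (10 equiv), CH2Cl2, −78 °C → rt, 16 h; H2O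
Reagents that add atoms: none
Why: Lewis-acid dealkylation in which BBr3 coordinates each oxygen and bromide attacks the methyl carbon (SN2), cleaving the three aryl methyl ethers and, on prolonged reaction at room temperature, the methyl ester by alkyl–oxygen scission, while the diaryl ether and the boron-chelated aldehyde survive; no stereocentre is formed.

Step 5
Reactants: 11 2-(2,4-dihydroxy-6-methylphenoxy)-3-formyl-4-hydroxy-6-methylbenzoic acid; 12 3-methylbut-2-enoic acid
Product: 15 Mollicellin A, via depsidone lactone 13 (not isolated), via aryl enone 14 (not isolated)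
Conditions: P2O5/MeSO3H (1:10 w/w), rt → 70 °C; ice water
Reagents that add atoms: none
Why: Proposed new method: in P2O5/MeSO3H both carboxylic acids are activated as mixed anhydrides or acylium ions, so the ring A acid is captured by the only OH of ring B ortho to the ether oxygen (seven-membered lactone; xanthone formation is blocked because both ortho carbons are substituted) while the 3-methylbut-2-enoyl cation acylates ring B ortho to the free OH and para to the other oxygen (the site at which orcinol-type rings acylate; the order of the two acylations may invert without consequence) and acid-catalysed 6-endo oxa-Michael addition closes the pyranone, the closest known reactions being the Friedel–Crafts acylation/oxa-Michael chromanone annulation of resorcinols with this acid in the same medium and the dehydrative lactonization of depsidone seco-acids; the product is achiral, so no stereocentre is set.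

**Compound list**

1 | 3-fluoro-5-methylanisole (1-fluoro-3-methoxy-5-methylbenzene) | COc1cc(C)cc(F)c1 | starting material
2 | (2-fluoro-6-methoxy-4-methylphenyl)lithium | COc1cc(C)cc(F)c1[Li] | intermediate (not isolated)
3 | lithium (dimethylamino)(2-fluoro-6-methoxy-4-methylphenyl)methanolate, racemic at the hemiaminal carbon | COc1cc(C)cc(F)c1C(O[Li])N(C)C | intermediate (not isolated)
4 | lithium (dimethylamino)(2-fluoro-3-lithio-6-methoxy-4-methylphenyl)methanolate, racemic | COc1cc(C)c([Li])c(F)c1C(O[Li])N(C)C | intermediate (not isolated)
5 | lithium (dimethylamino)[2-fluoro-6-methoxy-3-(methoxycarbonyl)-4-methylphenyl]methanolate, racemic | COC(=O)c1c(C)cc(OC)c(C(O[Li])N(C)C)c1F | intermediate (not isolated)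
6 | methyl 2-fluoro-3-formyl-4-methoxy-6-methylbenzoate | COC(=O)c1c(C)cc(OC)c(C=O)c1F | intermediate
7 | 2,4-dimethoxy-6-methylbenzaldehyde | COc1cc(C)c(C=O)c(OC)c1 | starting material
8 | 2,4-dimethoxy-6-methylphenyl formate | COc1cc(C)c(OC=O)c(OC)c1 | intermediate (not isolated)
9 | 2,4-dimethoxy-6-methylphenol | COc1cc(OC)c(O)c(C)c1 | intermediate
10 | methyl 2-(2,4-dimethoxy-6-methylphenoxy)-3-formyl-4-methoxy-6-methylbenzoate | COC(=O)c1c(C)cc(OC)c(C=O)c1Oc1c(C)cc(OC)cc1OC | intermediate
11 | 2-(2,4-dihydroxy-6-methylphenoxy)-3-formyl-4-hydroxy-6-methylbenzoic acid | Cc1cc(O)c(C=O)c(Oc2c(C)cc(O)cc2O)c1C(=O)O | intermediate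
12 | 3-methylbut-2-enoic acid | CC(C)=CC(=O)O | starting material
13 | 3,8-dihydroxy-1,6-dimethyl-11-oxo-11H-dibenzo[b,e][1,4]dioxepine-4-carbaldehyde | Cc1cc(O)c(C=O)c2c1C(=O)Oc1cc(O)cc(C)c1O2 | intermediate (not isolated)
14 | 3,8-dihydroxy-1,6-dimethyl-7-(3-methylbut-2-enoyl)-11-oxo-11H-dibenzo[b,e][1,4]dioxepine-4-carbaldehyde | Cc1cc(O)c(C=O)c2c1C(=O)Oc1cc(O)c(C(=O)C=C(C)C)c(C)c1O2 | intermediate (not isolated)
15 | Mollicellin A (achiral) | Cc1cc(O)c(C=O)c2c1C(=O)Oc1cc3c(c(C)c1O2)C(=O)CC(C)(C)O3 | target

**Totals and risks**

Total step count: 5. Longest linear sequence: 4 steps (1 → 6 → 10 → 11 → 15, or 7 → 9 → 10 → 11 → 15).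

Steps most likely to fail:

Step 1. The second metalation may go next to OMe or at the benzylic methyl, and the ortho-fluoro aryllithium can lose LiF. The fallback sets out from 1 and comes back at 6. Compound 1 is metalated once only (n-BuLi, THF, −78 °C; DMF; aqueous acid) and 2-fluoro-6-methoxy-4-methylbenzaldehyde F1 is isolated. NBS in MeCN brominates para to the methoxy group, at the carbon between F and Me, to give 3-bromo-2-fluoro-6-methoxy-4-methylbenzaldehyde F2. Palladium-catalysed methoxycarbonylation (Pd(OAc)2, Xantphos, CO 1 atm, MeOH, Na2CO3, toluene, 90 °C) then gives 6. The ester carbon is thus introduced by electrophilic substitution plus carbonylation instead of by deprotonation.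

Step 4. The hindered methyl ester may survive BBr3, and long exposure can damage the aldehyde. The fallback sets out from 10 and comes back at 11. The deprotection is split by mechanism: BBr3 at −78 → 0 °C for a short time cleaves only the three aryl methyl ethers and leaves methyl 2-(2,4-dihydroxy-6-methylphenoxy)-3-formyl-4-hydroxy-6-methylbenzoate F3. The ester is then dealkylated by SN2 attack of iodide on its methyl group (LiI, pyridine, reflux; acid work-up), which is indifferent to crowding at the carbonyl, to give 11.

Step 5. Acylation may occur between the two ring B oxygens, the free aldehyde may condense with the electron-rich ring in strong acid, and the lactone may undergo Fries-type scrambling. The fallback sets out from 9 and comes back at 15; it builds the pyranone before the aldehyde-bearing ring is present and closes the lactone alone at the end.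
- Phenol 9 is acylated with 12 in P2O5/MeSO3H at the only open position para to a methoxy group (between OMe and Me; the other open position lies between two methoxy groups) to give 1-(3-hydroxy-4,6-dimethoxy-2-methylphenyl)-3-methylbut-2-en-1-one F4.
- BCl3 in CH2Cl2 cleaves the methoxy group ortho to the ketone through the boron chelate, and the freed phenol closes by oxa-Michael addition on K2CO3/MeOH work-up to 6-hydroxy-7-methoxy-2,2,5-trimethylchroman-4-one F5.
- SNAr of F5 on 6 (K2CO3, DMF, 80 °C) gives methyl 3-formyl-4-methoxy-2-[(7-methoxy-2,2,5-trimethyl-4-oxochroman-6-yl)oxy]-6-methylbenzoate F6.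
- BBr3 removes the two remaining O-methyl groups and the ester methyl to give 3-formyl-4-hydroxy-2-[(7-hydroxy-2,2,5-trimethyl-4-oxochroman-6-yl)oxy]-6-methylbenzoic acid F7; any pyranone opened by retro-Michael reaction recloses on mild base work-up.
- Trifluoroacetic anhydride in CH2Cl2 closes the seven-membered lactone onto the only OH ortho to the ether oxygen to give 15.

**Further compounds**

F1 | step 1 | 2-fluoro-6-methoxy-4-methylbenzaldehyde | COc1cc(C)cc(F)c1C=O
F2 | step 1 | 3-bromo-2-fluoro-6-methoxy-4-methylbenzaldehyde | COc1cc(C)c(Br)c(F)c1C=O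
F3 | step 4 | methyl 2-(2,4-dihydroxy-6-methylphenoxy)-3-formyl-4-hydroxy-6-methylbenzoate | COC(=O)c1c(C)cc(O)c(C=O)c1Oc1c(C)cc(O)cc1O
F4 | step 5 | 1-(3-hydroxy-4,6-dimethoxy-2-methylphenyl)-3-methylbut-2-en-1-one | COc1cc(OC)c(C(=O)C=C(C)C)c(C)c1O
F5 | step 5 | 6-hydroxy-7-methoxy-2,2,5-trimethylchroman-4-one | COc1cc2OC(C)(C)CC(=O)c2c(C)c1O
F6 | step 5 | methyl 3-formyl-4-methoxy-2-[(7-methoxy-2,2,5-trimethyl-4-oxochroman-6-yl)oxy]-6-methylbenzoate | COC(=O)c1c(C)cc(OC)c(C=O)c1Oc1c(OC)cc2OC(C)(C)CC(=O)c2c1C
F7 | step 5 | 3-formyl-4-hydroxy-2-[(7-hydroxy-2,2,5-trimethyl-4-oxochroman-6-yl)oxy]-6-methylbenzoic acid | Cc1cc(O)c(C=O)c(Oc2c(O)cc3OC(C)(C)CC(=O)c3c2C)c1C(=O)O
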